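**Retrosynthetic overview**

- The strategy rests on one feature: C3 of the central pyranone (ring B) carries the ether oxygen to C7 of coumarin unit A. The C3=C4 bond of ring B is therefore disconnected to the OCH2 carbon of a (coumarin-7-yloxy)acetate ester and an ortho-formyl group on the biaryl phenol, and the C3–O bond becomes a plain phenol alkylation.
- The 2-formylaryl ester 12 comes from salicylaldehyde 7 and acid chloride 11, the latter made from umbelliferone and ethyl bromoacetate.
- Salicylaldehyde 7 comes from a Suzuki–Miyaura coupling that forms the C8–C8' biaryl bond, followed by Rieche formylation and chelation-controlled BCl3 cleavage of the one methyl ether ortho to the aldehyde. This fixes which oxygen is acylated.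
- Ring order: the pyranones of units A and C arrive intact in umbelliferone. The pyranone of unit B is the only ring built, and it is built last. Two O-methyl groups are then removed.

Key step: step 10

Remark: the target string carries no axial descriptor for the tetra-ortho-oxygenated C8–C8' biaryl axis, so the axis is formed without stereocontrol and all biaryl compounds are taken as racemates.

**Route**

Step 1
Reactants: 1 umbelliferone (7-hydroxy-2H-chromen-2-one)
Product: 2 7-hydroxy-8-iodo-2H-chromen-2-one
Conditions: I2 (1.0 equiv), KI, 20% aq. NH3, 0 °C → rt; then dilute H2SO4 to pH 3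
Reagents that add atoms: iodine, II
Why: Electrophilic aromatic iodination of the phenoxide should go to C8, the position ortho to the phenoxide oxygen and flanked by both ring oxygens, and one equivalent of iodine limits 6,8-diiodination.

Step 2
Reactants: 2 7-hydroxy-8-iodo-2H-chromen-2-one
Product: 3 8-iodo-7-methoxy-2H-chromen-2-one
Conditions: MeI, K2CO3, acetone, reflux
Reagents that add atoms: iodomethane, CI
Why: Williamson ether synthesis on the acidic coumarin phenol; the lactone and the aryl iodide are inert to carbonate in acetone.

Step 3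
Reactants: 3 8-iodo-7-methoxy-2H-chromen-2-one; 4 (2,6-dimethoxyphenyl)boronic acid
Product: 5 8-(2,6-dimethoxyphenyl)-7-methoxy-2H-chromen-2-one
Conditions: Pd(OAc)2 (5 mol %), SPhos (2-dicyclohexylphosphino-2',6'-dimethoxybiphenyl, 10 mol %), K3PO4 (anhydrous), 4 (2 equiv), toluene, 100 °C
Reagents that add atoms: none
Why: Suzuki–Miyaura coupling with a bulky dialkylbiarylphosphine, the ligand class established for tetra-ortho-substituted biaryls and for 2,6-dialkoxyphenylboronic acids; anhydrous phosphate in toluene leaves the lactone closed and slows protodeboronation.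

Step 4
Reactants: 5 8-(2,6-dimethoxyphenyl)-7-methoxy-2H-chromen-2-one
Product: 6 2,4-dimethoxy-3-(7-methoxy-2-oxo-2H-chromen-8-yl)benzaldehyde
Conditions: Cl2CHOMe, TiCl4, CH2Cl2, −20 → 0 °C; then ice-cold 1 M HCl
Reagents that add atoms: dichloromethyl methyl ether, COC(Cl)Cl; water, O
Why: Rieche formylation should attack the dimethoxyphenyl ring at C3', which is ortho to one methoxy group and para to the other and equivalent to C5' by symmetry, while the coumarin ring is deactivated by its lactone and by TiCl4 coordination; hydrolysis of the α-chloro ether gives the aldehyde.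

Step 5
Reactants: 6 2,4-dimethoxy-3-(7-methoxy-2-oxo-2H-chromen-8-yl)benzaldehyde
Product: 7 2-hydroxy-4-methoxy-3-(7-methoxy-2-oxo-2H-chromen-8-yl)benzaldehyde
Conditions: BCl3 (1.5 equiv), CH2Cl2, −78 → 0 °C; then H2O
Reagents that add atoms: none
Why: Chelation-controlled Lewis-acid ether cleavage, in which BCl3 bound between the formyl oxygen and the ortho methoxy oxygen delivers chloride to that methyl group only; the two non-chelating methyl ethers should survive at low temperature.

Step 6
Reactants: 1 umbelliferone; 8 ethyl bromoacetate
Product: 9 ethyl [(2-oxo-2H-chromen-7-yl)oxy]acetate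
Conditions: K2CO3, acetone, reflux
Reagents that add atoms: none
Why: Williamson ether synthesis of the phenoxide with a reactive α-bromo ester; this installs the future C3–O–C7 ether linkage.

Step 7
Reactants: 9 ethyl [(2-oxo-2H-chromen-7-yl)oxy]acetate
Product: 10 [(2-oxo-2H-chromen-7-yl)oxy]acetic acid
Conditions: LiOH·H2O, THF/H2O, 0 °C → rt; then 1 M HCl to pH 1
Reagents that add atoms: lithium hydroxide, [Li+].[OH-]
Why: Ester saponification; any coumarin ring opened by hydroxide re-lactonises on acidification because the cis-cinnamate geometry is retained.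

Step 8
Reactants: 10 [(2-oxo-2H-chromen-7-yl)oxy]acetic acid
Product: 11 [(2-oxo-2H-chromen-7-yl)oxy]acetyl chloride
Conditions: (COCl)2, DMF (cat.), CH2Cl2, 0 °C → rt; evaporate, use crude
Reagents that add atoms: oxalyl chloride, O=C(Cl)C(=O)Cl
Why: Acid chloride formation through the catalytic chloroiminium species under neutral, mild conditions that leave the lactone and aryl ether untouched.

Step 9
Reactants: 7 2-hydroxy-4-methoxy-3-(7-methoxy-2-oxo-2H-chromen-8-yl)benzaldehyde; 11 [(2-oxo-2H-chromen-7-yl)oxy]acetyl chloride
Product: 12 6-formyl-3-methoxy-2-(7-methoxy-2-oxo-2H-chromen-8-yl)phenyl [(2-oxo-2H-chromen-7-yl)oxy]acetate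
Conditions: pyridine, DMAP (cat.), CH2Cl2, 0 °C → rt; rapid work-up, use without long storage
Reagents that add atoms: none
Why: O-acylation of a phenol by an acid chloride under nucleophilic catalysis, directed to the only free hydroxyl; pyridine is too weak a base to trigger ketene formation or much premature ring closure, and any closure that does occur gives 13.

Step 10
Reactants: 12 6-formyl-3-methoxy-2-(7-methoxy-2-oxo-2H-chromen-8-yl)phenyl [(2-oxo-2H-chromen-7-yl)oxy]acetate
Product: 13 7-methoxy-8-(7-methoxy-2-oxo-2H-chromen-8-yl)-3-[(2-oxo-2H-chromen-7-yl)oxy]-2H-chromen-2-one (triumbelletin di-O-methyl ether)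
Conditions: DBU (1.5 equiv), MeCN, 4 Å molecular sieves, rt → 50 °C
Reagents that add atoms: none
Why: DBU reversibly deprotonates the OCH2 group, which is acidified by the aryl-ester carbonyl and the aryloxy oxygen, and the ester enolate adds to the neighbouring formyl group; the aldol then loses water by E1cB elimination through the same C3 carbanion, giving the C3=C4 bond of ring B. This is the Perkin-type intramolecular Knoevenagel condensation known for 2-formylaryl arylacetates and aryloxyacetates. The pyranone of unit B closes in a 6-(enolendo)-exo-trig mode, which is favoured. No stereocentre is formed and the alkene geometry is fixed by the ring. The step needs the acyl group on the oxygen ortho to the aldehyde, which is secured because that oxygen was the only free phenol of 7 (unmasked by chelation in step 5) while the other two phenols are methyl ethers that cannot accept the acyl group. Dry conditions suppress the competing loss of the activated aryl ester by hydrolysis or acyl transfer.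

Step 11
Reactants: 13 triumbelletin di-O-methyl ether
Product: 14 triumbelletin
Conditions: BBr3 (8 equiv), CH2Cl2, −78 °C → rt; then H2O
Reagents that add atoms: none
Why: Lewis-acid cleavage of aryl methyl ethers, in which bromide attacks the methyl carbon of the boron-bound ether; the three lactones and the C3–O–C7 ether offer only sp2 carbons on oxygen and should stay intact.

**Compound list**

1 | umbelliferone (7-hydroxy-2H-chromen-2-one) | O=c1ccc2ccc(O)cc2o1 | starting material
2 | 7-hydroxy-8-iodo-2H-chromen-2-one | Oc1ccc2ccc(=O)oc2c1I | intermediate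
3 | 8-iodo-7-methoxy-2H-chromen-2-one | COc1ccc2ccc(=O)oc2c1I | intermediate
4 | (2,6-dimethoxyphenyl)boronic acid | COc1cccc(OC)c1B(O)O | starting material
5 | 8-(2,6-dimethoxyphenyl)-7-methoxy-2H-chromen-2-one | COc1cccc(OC)c1-c1c(OC)ccc2ccc(=O)oc12 | intermediate
6 | 2,4-dimethoxy-3-(7-methoxy-2-oxo-2H-chromen-8-yl)benzaldehyde | COc1ccc(C=O)c(OC)c1-c1c(OC)ccc2ccc(=O)oc12 | intermediate
7 | 2-hydroxy-4-methoxy-3-(7-methoxy-2-oxo-2H-chromen-8-yl)benzaldehyde | COc1ccc(C=O)c(O)c1-c1c(OC)ccc2ccc(=O)oc12 | intermediate
8 | ethyl bromoacetate | CCOC(=O)CBr | starting material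
9 | ethyl [(2-oxo-2H-chromen-7-yl)oxy]acetate | CCOC(=O)COc1ccc2ccc(=O)oc2c1 | intermediate
10 | [(2-oxo-2H-chromen-7-yl)oxy]acetic acid | OC(=O)COc1ccc2ccc(=O)oc2c1 | intermediate
11 | [(2-oxo-2H-chromen-7-yl)oxy]acetyl chloride | ClC(=O)COc1ccc2ccc(=O)oc2c1 | intermediate
12 | 6-formyl-3-methoxy-2-(7-methoxy-2-oxo-2H-chromen-8-yl)phenyl [(2-oxo-2H-chromen-7-yl)oxy]acetate | O=Cc1ccc(OC)c(-c2c(OC)ccc3ccc(=O)oc23)c1OC(=O)COc1ccc2ccc(=O)oc2c1 | intermediate
13 | triumbelletin di-O-methyl ether | O=c1ccc2ccc(Oc3cc4ccc(OC)c(-c5c(OC)ccc6ccc(=O)oc56)c4oc3=O)cc2o1 | intermediate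
14 | triumbelletin | O=c1ccc2ccc(Oc3cc4ccc(O)c(-c5c(O)ccc6ccc(=O)oc56)c4oc3=O)cc2o1 | target

**Step count**

Total steps: 11. Longest linear sequence: 8 steps (steps 1–5, 9, 10, 11, from umbelliferone).

**Steps most likely to fail**

1. Step 10 (ring closure). The OCH2 group is only weakly acidic, so cleavage of the hindered, activated aryl ester by acyl transfer to the amidine base or to traces of water may outrun the aldol closure and return the phenol. The fallback sets out from 7 and 10 and comes back at 13. It is a one-pot Perkin–Oglialoro condensation: 7 and 10 are heated in Ac2O with NaOAc (or Et3N) at about 120 °C. The mixed anhydride of 10 is regenerated continuously, condenses at the aldehyde and lactonises, so no preformed ester has to survive. No new compound is isolated.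

2. Step 3 (biaryl coupling). Protodeboronation of the di-ortho-methoxy boronic acid may be faster than transmetalation to the hindered arylpalladium iodide, so that the iodide is left unconsumed or reduced. The fallback sets out from 3 and comes back at 5. It is a Negishi coupling, which has no protodeboronation channel and needs no base. 1,3-Dimethoxybenzene is lithiated between the two methoxy groups (n-BuLi, THF, 0 °C → rt) to give 2,6-dimethoxyphenyllithium F1. F1 is transmetalated with ZnCl2 to (2,6-dimethoxyphenyl)zinc chloride F2. F2 is coupled with 3 using Pd(OAc)2 and SPhos in THF at 65 °C; the arylzinc does not attack the lactone.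

3. Step 11 (final demethylation). The boron adducts of the tris-lactone may precipitate and leave one hindered methyl ether uncleaved, or long Lewis-acid exposure may degrade the product. The fallback sets out from 6 and comes back at 14; it moves the harsh demethylation to an early, simple compound and ends with a mild acetal hydrolysis.
   - 6 is fully demethylated with excess BBr3 (CH2Cl2, −78 °C → rt) to 2,4-dihydroxy-3-(7-hydroxy-2-oxo-2H-chromen-8-yl)benzaldehyde F3.
   - The two non-chelated phenols are protected with MOMCl (2.1 equiv) and K2CO3 in acetone to give 2-hydroxy-4-(methoxymethoxy)-3-[7-(methoxymethoxy)-2-oxo-2H-chromen-8-yl]benzaldehyde F4.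
   - Acylation with 11 (pyridine, DMAP, CH2Cl2) gives 6-formyl-3-(methoxymethoxy)-2-[7-(methoxymethoxy)-2-oxo-2H-chromen-8-yl]phenyl [(2-oxo-2H-chromen-7-yl)oxy]acetate F5.
   - DBU in MeCN closes ring B as in step 10 to give triumbelletin bis(methoxymethyl) ether F6.
   - HCl in MeOH at 50 °C releases 14.

**Further compounds**

F0 | step 10 | none | none
F1 | step 3 | 2,6-dimethoxyphenyllithium | [Li]c1c(OC)cccc1OC
F2 | step 3 | (2,6-dimethoxyphenyl)zinc chloride | COc1cccc(OC)c1[Zn]Cl
F3 | step 11 | 2,4-dihydroxy-3-(7-hydroxy-2-oxo-2H-chromen-8-yl)benzaldehyde | O=Cc1ccc(O)c(-c2c(O)ccc3ccc(=O)oc23)c1O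
F4 | step 11 | 2-hydroxy-4-(methoxymethoxy)-3-[7-(methoxymethoxy)-2-oxo-2H-chromen-8-yl]benzaldehyde | O=Cc1ccc(OCOC)c(-c2c(OCOC)ccc3ccc(=O)oc23)c1O
F5 | step 11 | 6-formyl-3-(methoxymethoxy)-2-[7-(methoxymethoxy)-2-oxo-2H-chromen-8-yl]phenyl [(2-oxo-2H-chromen-7-yl)oxy]acetate | O=Cc1ccc(OCOC)c(-c2c(OCOC)ccc3ccc(=O)oc23)c1OC(=O)COc1ccc2ccc(=O)oc2c1
F6 | step 11 | triumbelletin bis(methoxymethyl) ether | O=c1ccc2ccc(Oc3cc4ccc(OCOC)c(-c5c(OCOC)ccc6ccc(=O)oc56)c4oc3=O)cc2o1
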